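The vessel is closed, stirred and isothermal, and it holds Z and E through these steps:

    Z + E → Z.E (k1 = 0.27 M⁻¹ h⁻¹)
    Z + 2 E → Q (k2 = 0.94 M⁻² h⁻¹)
    Z + Z.E → Z.Z.E (k3 = 0.057 M⁻¹ h⁻¹)
    Z.E ⇌ X (K4 = 3.5, k4 = 0.0036 h⁻¹)

| flask | Z | E | time |
|---|---|---|---|
| cedar | 1.0 M | 0.800 equiv | 2.5 d |
| alder | 1.0 M | 0.800 equiv | 4.0 d |
| ash | 1.0 M | 0.800 equiv | 6.0 d |

- in percentages every species weighs as the Z in it: one Z.Z.E counts as two
- where a step has two of a species, its rate is k times that concentration squared, and two are used at each turn
- run time (cedar): 2.5 d

* which of the two there is more of at the end, counted by the Z in each, cedar (Z.E / Z.Z.E)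
* which of the two there is more of at the end, counted by the Z in each, alder (Z.E / Z.Z.E)
* which of the two there is more of at the end, counted by the Z in each, ash (Z.E / Z.Z.E)
* how much Z.E is there at the end, in percent of the Z charged: cedar
* how much Z.E is there at the end, in percent of the Z charged: alder
* how much Z.E is there at the end, in percent of the Z charged: ash

At the bench I treat Z.E as pseudo-first-order in Z. With Z as charged, its half-life by step 3 is 0.51 d, which leaves 3.27% of the Z.E made still standing in cedar. That rule needs Z in large excess over Z.E, so I test the excess.

While E lasts, Z cancels from the ratio of steps 1 and 2, and the split depends on E by itself. The two steps use E equally at a = 14.4% of the Z charged. Integrating that split with E run down to zero, in fractions of the charge: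

Q = (E − a·ln(1 + E/a))/2 = 26.5%

Z.E made, M = E − 2Q = 27.0%

Each turn of step 3 then takes one Z and one Z.E, so Z minus Z.E holds still. I carry that difference, the floor of Z, which is what stays of Z once Z.E has been paired off:

f = 1 − Q − 2M = 19.4%

Here the floor is 0.719 of M, so the excess the rule needs is absent and its number fails. Integrating the true rate gives a ratio that decays with constant k·f, where k = 0.057 M⁻¹ h⁻¹ times the Z charged:

r = Z.E/Z = M/(M + f)·exp(−k·f·t)

Z.E = f·r/(1 − r)·exp(−0.0036 h⁻¹·t)

The last factor is the forward loss to X, and I drop its return. I start the clock at zero as an approximation, because Z.E comes from step 1, and by that step E halves in 2.57 h with Z as charged, short against 2.5 d. This gives Z.E of 6.69% in cedar, 3.46% in alder and 1.55% in ash. My mark in each is Z.Z.E, which counts double.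

The forecast says Z.Z.E in each, with Z.E at 6.9% (6% to 8%), 3.5% (2.9% to 4.2%) and 1.6% (1.2% to 2.1%). Its ground is that Z.E “drains into Z.Z.E, which counts double”. My cedar figure stands lower than its figure.

The flask gives Z.E 7.07%, 3.62% and 1.64%, against Z.Z.E 34.5%, 40.4% and 43.8%, so Z.Z.E leads in each, and the forecast's values lie inside their ranges.

At the end of cedar, Z.E is made at 0.0146 of the rate at which it is used up, and Z minus Z.E reads 22.2%, against the floor of 19.4% plus the 2.68% standing as X. A flask like cedar with 0.480 equiv of E has Q = 13.5% and M = 21.1% by the same lines, hence a floor of 44.4% and Z.E of 2.72%, and that flask holds Q 13.5% and Z.E 3.00%.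

The numbers of this flask are those of an exercise; what happens was integrated by code.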